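**Plan**

1. Numbering and faces: daucane numbering is used (C1 = CH3-bearing ring-fusion carbon, C2, C3, C4 = isopropyl carbinol, C5 = ring-fusion CH, C6 = ester carbon, C7, C8 = CH3-bearing oxirane carbon, C9, C10; C14 = CH3 on C8). β is the face of the C4 and C6 oxygens; α is the face of the C1 methyl group, H5 and the oxirane oxygen. The target is taken exactly as drawn, i.e. the cis-fused (1S,4R,5S,6R,8R,9S) isomer.
2. Retrosynthetic cuts, in order: oxirane O and aryl ester; C4–isopropyl (organocerium + ketone); C6–O/C5–H (conjugate borylation of the enone C4(=O)–C5=C6); ring bond C1–C10 by a retro-[3,3] shift to a cis-divinylcyclopropane C6–C7–C8; vinyl C9=C10 from CH2OH, C7 from a zinc carbenoid, C5–C6 from a Stille coupling.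
3. Enabling feature: with C5=C6 written as the enone of a C4 ketone, the seven-membered ring C1–C10–C9=C8–C7–C6=C5 is a cyclohepta-1,4-diene whose two double bonds flank C7H2 opposite the sp3–sp3 bond C1–C10. This is the retron of the divinylcyclopropane rearrangement, and C7–C8(C14)–C9–C10 is one isoprene-type C5 unit.
4. Forward order: the cyclopentenone ring comes first; the C5 unit is joined at C5 as a (Z)-allylic alcohol and tied into a temporary cyclopropane; the seven-membered ring is closed last by the rearrangement, which consumes the cyclopropane. Enone hydration, isopropyl addition, esterification (phenol acetate removed in the same step) and epoxidation follow.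
5. Stereochemistry: reagent-controlled cyclopropanation sets C6/C8 and is relayed to quaternary C1 in the boat transition state; C6 by the chiral copper catalyst; C5 by protonation to the cis ring fusion; C4 by α-face addition to the cis-fused ketone; C8/C9 by peracid attack anti to the ester.

Key step: step 6

**Route**

Step 1
Reactants: 1 3-methylcyclopent-2-en-1-one
Product: 2 2-iodo-3-methylcyclopent-2-en-1-one
Conditions: I2, K2CO3, DMAP (cat.), THF–H2O (1:1), rt
Reagents that add atoms: iodine, II
Why: α-iodination of an enone (amine conjugate addition, iodination of the enolate, elimination) places iodine regiospecifically on C5 and creates no stereocentre.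

Step 2
Reactants: 3 prop-2-yn-1-ol
Product: 5 (2Z)-2-methyl-3-(tributylstannyl)prop-2-en-1-ol, via alkenylmagnesium alkoxide 4 (not isolated)
Conditions: MeMgBr (2.2 equiv), CuI (10 mol %), THF, −10 °C → rt; then Bu3SnCl, 0 °C → rt
Reagents that add atoms: methylmagnesium bromide, C[Mg]Br; tributyltin chloride, CCCC[Sn](Cl)(CCCC)CCCC
Why: copper-catalysed anti-carbomagnesiation of a propargylic alkoxide (Duboudin–Jousseaume reaction) puts methyl on C8 and magnesium on C6 in a five-membered chelate, so stannylation with retention fixes the Z geometry (tin cis to CH2OH) that later becomes the cis relationship on the cyclopropane.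

Step 3
Reactants: 2 2-iodo-3-methylcyclopent-2-en-1-one; 5 (2Z)-2-methyl-3-(tributylstannyl)prop-2-en-1-ol
Product: 6 2-[(1Z)-3-hydroxy-2-methylprop-1-en-1-yl]-3-methylcyclopent-2-en-1-one
Conditions: Pd(PPh3)4 (5 mol %), CuI (10 mol %), DMF, 50 °C
Reagents that add atoms: none
Why: copper-assisted Stille coupling of an α-iodoenone with an alkenylstannane forms the C5–C6 bond with retention of the Z geometry and tolerates the free hydroxyl and the ketone.

Step 4
Reactants: 6 2-[(1Z)-3-hydroxy-2-methylprop-1-en-1-yl]-3-methylcyclopent-2-en-1-one
Product: 7 2-[(1S,2R)-2-(hydroxymethyl)-2-methylcyclopropyl]-3-methylcyclopent-2-en-1-one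
Conditions: Zn(CH2I)2·DME (from Et2Zn and CH2I2), (4S,5S)-2-butyl-N,N,N′,N′-tetramethyl-1,3,2-dioxaborolane-4,5-dicarboxamide (1.2 equiv), CH2Cl2, −10 °C → rt
Reagents that add atoms: diiodomethane, ICI
Why: Charette asymmetric Simmons–Smith cyclopropanation, in which the zinc alkoxide bound to the chiral dioxaborolane delivers CH2 (C7) stereospecifically to one face of the only hydroxyl-bearing, electron-rich alkene (the enone double bond is tetrasubstituted and electron-poor), so C6 and C8 are set together with CH2OH and the cyclopentenone cis; the (4S,5S) controller is chosen because its antipode converts cinnamyl alcohol into the (1S,2S) product, which corresponds to the opposite face here.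

Step 5
Reactants: 7 2-[(1S,2R)-2-(hydroxymethyl)-2-methylcyclopropyl]-3-methylcyclopent-2-en-1-one
Product: 8 (1R,2S)-1-methyl-2-(2-methyl-5-oxocyclopent-1-en-1-yl)cyclopropane-1-carbaldehyde
Conditions: Dess–Martin periodinane, pyridine, CH2Cl2, 0 °C → rt
Reagents that add atoms: none
Why: Dess–Martin oxidation of the primary alcohol under buffered conditions touches no stereocentre, and the aldehyde cannot epimerise because its α carbon is quaternary.

Step 6
Reactants: 8 (1R,2S)-1-methyl-2-(2-methyl-5-oxocyclopent-1-en-1-yl)cyclopropane-1-carbaldehyde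
Product: 10 (3aS)-3a,6-dimethyl-3,3a,4,7-tetrahydroazulen-1(2H)-one, via cis-divinylcyclopropane 9 (not isolated)
Conditions: Ph3PCH3Br, KN(SiMe3)2 (1.05 equiv ylide), THF, −78 → 0 °C; then PhMe, 110 °C
Reagents that add atoms: methyltriphenylphosphonium bromide, C[P+](c1ccccc1)(c1ccccc1)c1ccccc1.[Br-]
Why: Wittig methylenation of the aldehyde gives cis-1,2-dialkenylcyclopropane 9, in which the vinyl group (C9=C10) and the enone double bond (C5=C1) sit on the same face of the three-membered ring, and on warming 9 undergoes the concerted suprafacial [3,3] shift (divinylcyclopropane–cycloheptadiene rearrangement, a strain-driven Cope rearrangement) through the boat transition state with both alkenyl groups folded over the cyclopropane. The seven-membered ring is closed by forming the C10–C1 σ bond in a six-centre pericyclic closure that cuts the temporary cyclopropane bond C6–C8 (a 3 → 7 ring enlargement needing neither dilution nor reagent), and C8=C9 (trisubstituted, Z by ring constraint) and C5=C6 emerge exactly where the oxirane and the C5–H/C6–O pair are needed. The only new stereocentre, quaternary C1, is set by chirality transfer: the boat geometry lets C10 reach one face of C1 only, so (1S,2S)-9 should give (3aS)-10 and the two cyclopropane stereocentres, which become sp2, are traded for it. The closest known reaction types are the olefination/rearrangement sequences of cis-2-alkenylcyclopropanecarbaldehydes and the cyclopropyl-enone annulations used for hydroazulenes, including cases that build a quaternary centre at a fully substituted, acceptor-conjugated alkene terminus. The step needs the cis relationship of the two alkenyl groups (secured by the Z geometry of 6 and the stereospecific methylene transfer) and olefination of the aldehyde in preference to the enone carbonyl (secured by low temperature and one equivalent of ylide); the C1 methyl group points at the cyclopropane CH2 in the transition state, which is why heating to about 110 °C is planned.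

Step 7
Reactants: 10 (3aS)-3a,6-dimethyl-3,3a,4,7-tetrahydroazulen-1(2H)-one
Product: 12 (3aS,8R,8aS)-8-hydroxy-3a,6-dimethyl-3,3a,4,7,8,8a-hexahydroazulen-1(2H)-one, via β-boryl ketone 11 (not isolated)
Conditions: B2pin2, CuCl (5 mol %), QuinoxP* (6 mol %), NaOtBu (5 mol %), MeOH (2 equiv), THF, 0 °C; then NaBO3·4H2O, THF–H2O, 0 °C → rt
Reagents that add atoms: bis(pinacolato)diboron, CC1(C)OB(OC1(C)C)B1OC(C)(C)C(C)(C)O1; sodium perborate, [Na+].[O-]OB=O
Why: copper-catalysed conjugate borylation of the enone followed by stereoretentive C–B oxidation (a formal anti-Markovnikov hydration of C5=C6), in which the boryl–copper species adds to the β face of C6 under control of the chiral bisphosphine (the ligand antipode used being the one matched to delivery anti to the C1 methyl group) and the enolate is protonated at C5 anti to the bulky boronate, giving the cis ring fusion that is also expected to be the thermodynamic one for this epimerisable centre.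

Step 8
Reactants: 12 (3aS,8R,8aS)-8-hydroxy-3a,6-dimethyl-3,3a,4,7,8,8a-hexahydroazulen-1(2H)-one
Product: 13 (3R,3aS,4R,8aS)-6,8a-dimethyl-3-(propan-2-yl)-1,2,3,3a,4,5,8,8a-octahydroazulene-3,4-diol
Conditions: iPrMgCl (3.5 equiv), CeCl3 (anhydrous, 3.5 equiv), THF, −78 → −20 °C
Reagents that add atoms: isopropylmagnesium chloride, CC(C)[Mg]Cl
Why: organocerium (Imamoto) 1,2-addition to an enolisable ketone, where the weakly basic reagent avoids enolisation and retro-aldol cleavage of the β-alkoxide, and isopropyl attacks C4 from the α (convex) face, anti to the adjacent C5–C6 bond and the cerium-bound C6 alkoxide, so the new tertiary hydroxyl is β and cis to the C6 oxygen.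

Step 9
Reactants: 13 (3R,3aS,4R,8aS)-6,8a-dimethyl-3-(propan-2-yl)-1,2,3,3a,4,5,8,8a-octahydroazulene-3,4-diol; 14 4-(acetyloxy)benzoic acid
Product: 16 (3R,3aS,4R,8aS)-3-hydroxy-6,8a-dimethyl-3-(propan-2-yl)-1,2,3,3a,4,5,8,8a-octahydroazulen-4-yl 4-hydroxybenzoate, via acetate-protected ester 15 (not isolated)
Conditions: DCC, DMAP (cat.), CH2Cl2, 0 °C → rt; then NH3 (7 M in MeOH), 0 °C
Reagents that add atoms: none
Why: Steglich esterification acylates only the secondary C6 hydroxyl (the tertiary C4 hydroxyl is inert) with retention because the C6–O bond is not touched, and mild ammonolysis then cleaves the aryl acetate much faster than the hindered alkyl aroate.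

Step 10
Reactants: 16 (3R,3aS,4R,8aS)-3-hydroxy-6,8a-dimethyl-3-(propan-2-yl)-1,2,3,3a,4,5,8,8a-octahydroazulen-4-yl 4-hydroxybenzoate
Product: 17 (1S,4R,5S,6R,8R,9S)-8,9-epoxy-4-hydroxydaucan-6-yl 4-hydroxybenzoate (target)
Conditions: mCPBA, NaHCO3, CH2Cl2, 0 °C
Reagents that add atoms: 3-chloroperoxybenzoic acid, OOC(=O)c1cccc(Cl)c1
Why: Prilezhaev epoxidation of the only electron-rich (trisubstituted) alkene, with the peracid expected to approach the α face, anti to the C6 aroyloxy group and to the cyclopentane ring that folds over the β face of the cis-fused bicycle, giving the oxirane cis to the C1 methyl group, while the bicarbonate buffer prevents acid-induced opening of the epoxide by the C4 hydroxyl.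

**Compound list**

1 | 3-methylcyclopent-2-en-1-one | CC1=CC(=O)CC1 | starting material
2 | 2-iodo-3-methylcyclopent-2-en-1-one | CC1=C(I)C(=O)CC1 | intermediate
3 | prop-2-yn-1-ol | C#CCO | starting material
4 | (Z)-3-magnesio-2-methylprop-2-en-1-olate chelate (4-methyl-2,5-dihydro-1,2-oxamagnesole) | CC1=C[Mg]OC1 | intermediate (not isolated)
5 | (2Z)-2-methyl-3-(tributylstannyl)prop-2-en-1-ol | CCCC[Sn](CCCC)(CCCC)/C=C(C)\CO | intermediate
6 | 2-[(1Z)-3-hydroxy-2-methylprop-1-en-1-yl]-3-methylcyclopent-2-en-1-one | O=C1CCC(C)=C1/C=C(C)\CO | intermediate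
7 | 2-[(1S,2R)-2-(hydroxymethyl)-2-methylcyclopropyl]-3-methylcyclopent-2-en-1-one (CH2OH cis to the cyclopentenone) | O=C1CCC(C)=C1[C@H]2C[C@@]2(C)CO | intermediate
8 | (1R,2S)-1-methyl-2-(2-methyl-5-oxocyclopent-1-en-1-yl)cyclopropane-1-carbaldehyde | O=C1CCC(C)=C1[C@H]2C[C@@]2(C)C=O | intermediate
9 | 2-[(1S,2S)-2-ethenyl-2-methylcyclopropyl]-3-methylcyclopent-2-en-1-one (vinyl cis to the cyclopentenone) | O=C1CCC(C)=C1[C@H]2C[C@@]2(C)C=C | intermediate (not isolated)
10 | (3aS)-3a,6-dimethyl-3,3a,4,7-tetrahydroazulen-1(2H)-one | O=C1CC[C@@]2(C)CC=C(C)CC=C21 | intermediate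
11 | (3aS,8R,8aR)-3a,6-dimethyl-8-(4,4,5,5-tetramethyl-1,3,2-dioxaborolan-2-yl)-3,3a,4,7,8,8a-hexahydroazulen-1(2H)-one | O=C1CC[C@@]2(C)CC=C(C)C[C@@H](B3OC(C)(C)C(C)(C)O3)[C@H]21 | intermediate (not isolated)
12 | (3aS,8R,8aS)-8-hydroxy-3a,6-dimethyl-3,3a,4,7,8,8a-hexahydroazulen-1(2H)-one | O=C1CC[C@@]2(C)CC=C(C)C[C@@H](O)[C@H]21 | intermediate
13 | (3R,3aS,4R,8aS)-6,8a-dimethyl-3-(propan-2-yl)-1,2,3,3a,4,5,8,8a-octahydroazulene-3,4-diol | CC(C)[C@]1(O)CC[C@@]2(C)CC=C(C)C[C@@H](O)[C@H]21 | intermediate
14 | 4-(acetyloxy)benzoic acid | CC(=O)Oc1ccc(cc1)C(=O)O | starting material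
15 | (3R,3aS,4R,8aS)-3-hydroxy-6,8a-dimethyl-3-(propan-2-yl)-1,2,3,3a,4,5,8,8a-octahydroazulen-4-yl 4-(acetyloxy)benzoate | CC(C)[C@]1(O)CC[C@@]2(C)CC=C(C)C[C@@H](OC(=O)c3ccc(OC(C)=O)cc3)[C@H]21 | intermediate (not isolated)
16 | (3R,3aS,4R,8aS)-3-hydroxy-6,8a-dimethyl-3-(propan-2-yl)-1,2,3,3a,4,5,8,8a-octahydroazulen-4-yl 4-hydroxybenzoate | CC(C)[C@]1(O)CC[C@@]2(C)CC=C(C)C[C@@H](OC(=O)c3ccc(O)cc3)[C@H]21 | intermediate
17 | (1S,4R,5S,6R,8R,9S)-8,9-epoxy-4-hydroxydaucan-6-yl 4-hydroxybenzoate (the 6,7-epoxide of 16 in azulene numbering, oxirane cis to the 8a-methyl group and trans to the ester) | CC(C)[C@]1(O)CC[C@@]2(C)C[C@@H]3O[C@]3(C)C[C@@H](OC(=O)c3ccc(O)cc3)[C@H]21 | target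

**Step count and risks**

Total step count: 10. Longest linear sequence: 9 steps (steps 1 and 3 to 10; the branch through step 2 is equally long).

The three steps most likely to fail:

Step 6. The rearrangement may be too slow, because the C1 methyl group on the tetrasubstituted enone terminus is pressed against the cyclopropane CH2 in the boat transition state. At the temperature then needed, homolytic one-centre epimerisation of the cyclopropane (loss of the cis relationship and of enantiomeric purity) or base-induced migration of the skipped diene into conjugation may compete, and the ylide may also attack the enone carbonyl. The fallback closes the seven-membered ring by ring-closing metathesis instead and sets out from 1. Catalytic enantioselective 1,2-allylboration of 1 (allylboronic acid pinacol ester, chiral 3,3′-dibromo-BINOL catalyst) would give (1S)-3-methyl-1-(prop-2-en-1-yl)cyclopent-2-en-1-ol F1. Anionic oxy-Cope rearrangement (KH, 18-crown-6, THF) moves the allyl group suprafacially from C4 to C1 and gives the regiodefined enolate, which after transmetallation with ZnCl2 is added to 3-methylbut-3-enal to give the aldol (3S)-2-(1-hydroxy-3-methylbut-3-en-1-yl)-3-methyl-3-(prop-2-en-1-yl)cyclopentan-1-one F2 as a mixture at C5 and C6. Ring-closing metathesis with the second-generation Grubbs catalyst gives the hydroxy ketone mixture (3aS)-8-hydroxy-3a,6-dimethyl-3,3a,4,7,8,8a-hexahydroazulen-1(2H)-one F3. Dehydration (MsCl, Et3N; then DBU) erases C5 and C6 and returns to the route at 10.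

Step 7. Facial selectivity of the boryl transfer to C6 may be poor, because the two faces of the enone are shielded to a similar degree by the C1 methyl group and by C10. Protonation at C5 may give the trans-fused epimer, and the alkoxide base may move the C8=C9 double bond into conjugation. The fallback sets out from 10: nucleophilic (Weitz–Scheffer) epoxidation with t-BuOOH and DBU would give the β-epoxy ketone (3aS)-8,8a-epoxy-3a,6-dimethyl-3,3a,4,7,8,8a-hexahydroazulen-1(2H)-one F4 (oxirane trans to the 3a-methyl group). SmI2 (THF–MeOH, −78 °C) then cleaves the C5–O bond of the α,β-epoxy ketone and keeps the C6 hydroxyl, with C5 set by protonation of the samarium enolate or by equilibration. This returns to the route at 12.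

Step 10. The peracid may approach the β face, or show no preference, because the α face carries the angular methyl group. The fallback sets out from 15, which is then isolated before the ammonolysis. NBS in aqueous DME would give the bromohydrin 7-bromo-3,6-dihydroxy-6,8a-dimethyl-3-(propan-2-yl)decahydroazulen-4-yl 4-(acetyloxy)benzoate F5 (azulene numbering; Br trans and 6-OH cis to the 8a-methyl group) by anti opening of the bromonium ion formed on the more accessible face, with water entering at the tertiary C8. K2CO3 in MeOH then closes the oxirane with inversion at C9, on the face opposite to the one attacked first, and removes the phenolic acetate in the same operation. This returns to the route at 17.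

**Further compounds**

F1 | step 6 | (1S)-3-methyl-1-(prop-2-en-1-yl)cyclopent-2-en-1-ol | C=CC[C@@]1(O)CCC(C)=C1
F2 | step 6 | (3S)-2-(1-hydroxy-3-methylbut-3-en-1-yl)-3-methyl-3-(prop-2-en-1-yl)cyclopentan-1-one (mixture at C2 and the carbinol carbon) | O=C1CC[C@@](C)(CC=C)C1C(O)CC(C)=C
F3 | step 6 | (3aS)-8-hydroxy-3a,6-dimethyl-3,3a,4,7,8,8a-hexahydroazulen-1(2H)-one (12 together with its C8 and C8a diastereomers) | O=C1CC[C@@]2(C)CC=C(C)CC(O)C21
F4 | step 7 | (3aS)-8,8a-epoxy-3a,6-dimethyl-3,3a,4,7,8,8a-hexahydroazulen-1(2H)-one (oxirane trans to the 3a-methyl group) | O=C1CC[C@@]2(C)CC=C(C)C[C@H]3O[C@]321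
F5 | step 10 | 7-bromo-3,6-dihydroxy-6,8a-dimethyl-3-(propan-2-yl)decahydroazulen-4-yl 4-(acetyloxy)benzoate (Br trans and 6-OH cis to the 8a-methyl group) | CC(C)[C@]1(O)CC[C@@]2(C)C[C@@H](Br)[C@](C)(O)C[C@@H](OC(=O)c3ccc(OC(C)=O)cc3)[C@H]21
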